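Its constants were set for the occasion; the run is a simulation.

The vessel is a stirred, isothermal tank into which partner goes in portions while the initiator slowly dies.

starting material 10 mM; partner 10.0 mM (in portions, 4); protic impurity 1.00 mM; initiator 0.50 mM; time 15 d; the portions of partner follow each other after 2.5 h, the first at the start

    initiator → 2 initiating radical (k1 = 0.056 /h)
    starting material + second chain carrier → released group + first chain carrier (k2 = 2.8 × 10⁶ /M/h)
    partner → decomposed reagent (k3 = 0.030 /h)
    2 first chain carrier → ended chains A (k4 = 1 × 10⁷ /M/s)
    starting material + protic impurity → quenched substrate (k5 = 40 /M/h)
    2 second chain carrier → ended chains B (k6 = 1.0 × 10⁷ /M/s)
    starting material ⇌ dormant form (K7 = 0.80, k7 = 0.045 /h)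
    partner + first chain carrier → product + second chain carrier (k8 = 1.2 × 10⁶ /M/h)
    starting material + initiating radical → capped initiator + first chain carrier (k9 = 2.6 × 10⁷ /M/h)

- in percentages every species weighs as the starting material in it: one ended chains A counts as two
- where a step has two of a species, its rate is k times that concentration squared, and two are used at each turn
- what has gone from starting material into another species counts as reacted, even if it can come back
- run time (flask): 15 d

* part of the starting material gone at 15 d
* the product standing at 15 d, as a percentage of the starting material charged

What makes product? The first chain carrier takes partner and gives product, and the second chain carrier formed there restores it from starting material. Partner therefore sees a pseudo-first-order loss of 1.2 × 10⁶ /M/h times [first chain carrier], racing its own decay at 0.030 /h.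

How much carrier stands? At the start a first chain carrier lasts about 1.79 s, far shorter than partner's half-life of 0.963 d. So its level follows its source: making balances ending, and [first chain carrier] is the square root of 0.056 /h times [initiator] over 1 × 10⁷ /M/s, or 2.79 × 10⁻⁵ mM on the full charge.

And later? Because of that root, the level halves in twice the initiator's half-life, in 1.03 d, close to partner's 0.963 d. The two clocks nearly coincide, so the loss equation integrates in closed form.

Let the dose be the carrier's loss rate on partner, summed over the run and counted in lifetimes. The average portion enters at 3.75 h, so the dose is 1.08. Dose minus one, plus e to the minus dose, all over dose, gives 0.388: this is the partner's share, the part of charged partner that ends as product. My product is therefore 38.8%.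

Didn't you ignore the second carrier's ending? Yes. Taken at both full charges, the ratio of its ending to the first carrier's is 0.184, and this is no ceiling, since at a given [partner] the ratio grows as [starting material] falls. That ending removes carriers as well, so I expect my share to be slightly high.

And the starting material? Product costs 3.88 mM, capping costs 1.00 mM, and the impurity, whose half-life of 1.73 h is short against 15 d, costs 1.00 mM. The remainder divides with the dormant form at 0.80, because that exchange, both directions together, relaxes with a half-life of 0.285 d, also short against 15 d. I commit to 77.1% gone.

The forecast gave 76% and 37%, reasoning that “each partner portion splits between product and its own decay”.

The flask gives 74.4% gone and 35.3% product. At 0.844 d this flask loses partner to decay 1.8 times as fast as to product, while the share implies 1.58 over the whole run. The neighbour charged with 17 mM of starting material has the same dose by this reckoning, so the share puts its product at 22.8% of its charge, and it stands at 21.8%.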